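## Retrosynthetic overview

1. The acetate comes from selective O-acetylation; the ring acetyl group comes from a Pd-catalysed Heck coupling of a cyclohexenyl triflate (made from an enol silane) with butyl vinyl ether.
2. The side chain is joined at the bond between the tertiary carbinol carbon and its CH2 neighbour: Felkin-controlled addition of a C6 organocerium (from propane-1,3-diol and 2-bromopropene, asymmetric Ni/Cr coupling) to a C1 methyl ketone.
3. The C1 acetyl group comes from the hydrindanone by enol triflate formation, the same Heck coupling, and hydrogenation from the face opposite the angular methyl group.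
4. Five-membered ring (formed second): Rh-catalysed aldehyde C–H activation (intramolecular hydroacylation of the angular vinyl group) gives the trans-hydrindan-1-one.
5. Six-membered ring (formed first): enantioselective Diels–Alder reaction of a 2-silyloxybutadiene with methyl (E)-3-methyl-4-oxobut-2-enoate; the E geometry fixes the trans ring fusion.

Assumption: the Corey oxazaborolidinium catalyst (step 3) and the Kishi-type sulfonamide ligand (step 12) are used in the enantiomeric series that gives the configurations drawn; the (S)-catalyst and (R)-ligand named below are assumed, and the mirror-image catalyst or ligand would be used if the sense were opposite.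

## Route

Step 1
Reactants: 1 methyl 3-methylbut-2-enoate
Product: 2 methyl (2E)-3-methyl-4-oxobut-2-enoate
Conditions: SeO2 (1.1 equiv), 1,4-dioxane, reflux
Reagents that add atoms: selenium dioxide, O=[Se]=O
Why: Riley allylic oxidation with SeO2 (ene reaction, then [2,3]-shift) oxidises the methyl group trans to the ester of the β,β-dimethylacrylate to the conjugated (E)-aldehyde, a standard entry to 3-formylcrotonates.

Step 2
Reactants: 3 but-3-en-2-one
Product: 4 2-[(triisopropylsilyl)oxy]buta-1,3-diene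
Conditions: TIPSOTf, Et3N, Et2O, 0 °C to rt
Reagents that add atoms: triisopropylsilyl trifluoromethanesulfonate, CC(C)[Si](C(C)C)(C(C)C)OS(=O)(=O)C(F)(F)F
Why: Soft enolisation and O-silylation of the enone on its methyl side (silyl triflate and amine) gives the 2-silyloxydiene, the standard preparation of this Diels–Alder diene.

Step 3
Reactants: 2 methyl (2E)-3-methyl-4-oxobut-2-enoate; 4 2-[(triisopropylsilyl)oxy]buta-1,3-diene
Product: 5 methyl (1R,6R)-6-formyl-6-methyl-3-[(triisopropylsilyl)oxy]cyclohex-3-ene-1-carboxylate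
Conditions: (S)-o-tolyl-CBS oxazaborolidine·HNTf2 (20 mol%), CH2Cl2, −78 to −40 °C
Reagents that add atoms: none
Why: Catalytic enantioselective Diels–Alder reaction in which the boron-bound formyl group of the α-methyl enal makes the ester-bearing carbon the electrophilic terminus (so the silyloxy carbon ends up para to the new quaternary carbon), the E geometry of 2 is transferred suprafacially into the trans relationship of CHO and CO2Me, and the chiral oxazaborolidinium shields one enal face, which sets both stereocentres (1R,6R) at once.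

Step 4
Reactants: 5 methyl (1R,6R)-6-formyl-6-methyl-3-[(triisopropylsilyl)oxy]cyclohex-3-ene-1-carboxylate
Product: 6 methyl (1R,6S)-6-ethenyl-6-methyl-3-[(triisopropylsilyl)oxy]cyclohex-3-ene-1-carboxylate
Conditions: Ph3PCH3Br, KOtBu, THF, 0 °C to rt
Reagents that add atoms: methyltriphenylphosphonium bromide, C[P+](c1ccccc1)(c1ccccc1)c1ccccc1.[Br-]
Why: Wittig methylenation is selective for the non-enolisable neopentyl aldehyde over the ester and the enol silane and leaves both stereocentres untouched (the descriptor at C6 changes only through CIP priorities).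

Step 5
Reactants: 6 methyl (1R,6S)-6-ethenyl-6-methyl-3-[(triisopropylsilyl)oxy]cyclohex-3-ene-1-carboxylate
Product: 7 (1R,6S)-6-ethenyl-6-methyl-3-[(triisopropylsilyl)oxy]cyclohex-3-ene-1-carbaldehyde
Conditions: DIBAL-H (1.1 equiv), CH2Cl2, −78 °C; MeOH quench at −78 °C, Rochelle salt
Reagents that add atoms: none
Why: Partial DIBAL-H reduction of the hindered α-branched methyl ester stops at the tetrahedral aluminium hemiacetal at −78 °C and releases the aldehyde on non-basic work-up, so the α-stereocentre is not epimerised.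

Step 6
Reactants: 7 (1R,6S)-6-ethenyl-6-methyl-3-[(triisopropylsilyl)oxy]cyclohex-3-ene-1-carbaldehyde
Product: 8 (3aR,7aR)-3a-methyl-6-[(triisopropylsilyl)oxy]-2,3,3a,4,7,7a-hexahydro-1H-inden-1-one (trans-fused)
Conditions: [Rh(nbd)(dppe)]BF4 (5 mol%, activated with H2), CH2Cl2, rt
Reagents that add atoms: none
Why: Proposed new method: cationic Rh(I)–dppe should oxidatively add the formyl C–H bond of 7, insert the pendant vinyl group into Rh–H with Rh at the terminal carbon to give a six-membered acyl rhodacycle, and reductively eliminate the C1–C2 bond, closing the cyclopentanone under neutral conditions so that the trans-related C3a/C7a centres are carried over unchanged (the vinyl group on a quaternary carbon has no allylic hydrogen to isomerise, benefits from the Thorpe–Ingold effect and lies gauche to the formyl group in the diequatorial half-chair); the closest known reaction is the Rh(I)-catalysed intramolecular hydroacylation of simple 4-pentenals to cyclopentanones, which has not been shown for closing a trans-fused hydrindan-1-one from an α-epimerisable ring aldehyde onto a vinyl group at a quaternary ring-fusion carbon in the presence of an enol silane.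

Step 7
Reactants: 8 (3aR,7aR)-3a-methyl-6-[(triisopropylsilyl)oxy]-2,3,3a,4,7,7a-hexahydro-1H-inden-1-one
Product: 10 (3aS,7aR)-3a-methyl-6-[(triisopropylsilyl)oxy]-3a,4,7,7a-tetrahydro-3H-inden-1-yl trifluoromethanesulfonate, via potassium enolate 9 (not isolated)
Conditions: KHMDS, THF, −78 °C; then PhNTf2, −78 to 0 °C
Reagents that add atoms: N-phenylbis(trifluoromethanesulfonimide), O=S(=O)(N(c1ccccc1)S(=O)(=O)C(F)(F)F)C(F)(F)F
Why: Kinetic deprotonation with KHMDS occurs at the C2 methylene and not at the ring-fusion C7a–H, and O-triflation of the enolate (enol triflate formation) locks the trans fusion.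

Step 8
Reactants: 10 (3aS,7aR)-3a-methyl-6-[(triisopropylsilyl)oxy]-3a,4,7,7a-tetrahydro-3H-inden-1-yl trifluoromethanesulfonate; 11 butyl vinyl ether
Product: 13 1-[(3aR,7aR)-3a-methyl-6-[(triisopropylsilyl)oxy]-3a,4,7,7a-tetrahydro-3H-inden-1-yl]ethan-1-one, via butoxydiene 12 (not isolated)
Conditions: Pd(OAc)2 (3 mol%), dppp (6 mol%), Et3N, 11 (5 equiv), DMF, 70 °C; then 5% aq. oxalic acid, THF, 0 °C
Reagents that add atoms: water, O
Why: Heck coupling of the enol triflate with the electron-rich vinyl ether under cationic Pd/dppp conditions takes place at the α-carbon of the vinyl ether, and mild acid hydrolysis of the resulting 2-butoxydiene unmasks the methyl ketone while the bulkier TIPS enol ether survives.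

Step 9
Reactants: 13 1-[(3aR,7aR)-3a-methyl-6-[(triisopropylsilyl)oxy]-3a,4,7,7a-tetrahydro-3H-inden-1-yl]ethan-1-one
Product: 14 1-[(1S,3aR,7aS)-3a-methyl-6-[(triisopropylsilyl)oxy]-2,3,3a,4,7,7a-hexahydro-1H-inden-1-yl]ethan-1-one
Conditions: H2 (1 atm), 10% Pd/C, EtOAc, rt
Reagents that add atoms: none
Why: Heterogeneous hydrogenation reduces the conjugated C1=C2 bond faster than the hindered enol silane and adds H2 syn from the face opposite the axial angular methyl group, which puts H-1 cis to H-7a and the acetyl group cis to the methyl group (1S), as in the hydrogenation of 16-dehydro-20-oxo steroids.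

Step 10
Reactants: 15 propane-1,3-diol
Product: 16 3-[(4-methoxybenzyl)oxy]propan-1-ol
Conditions: Ag2O, PMBCl, CH2Cl2, rt
Reagents that add atoms: 4-methoxybenzyl chloride, COc1ccc(CCl)cc1
Why: Silver(I) oxide-mediated Williamson etherification of a symmetrical diol stops cleanly at the mono-PMB ether.

Step 11
Reactants: 16 3-[(4-methoxybenzyl)oxy]propan-1-ol
Product: 17 3-[(4-methoxybenzyl)oxy]propanal
Conditions: TEMPO (10 mol%), PhI(OAc)2, CH2Cl2, rt
Reagents that add atoms: none
Why: TEMPO/PhI(OAc)2 oxidation stops at the aldehyde and is neutral enough to avoid β-elimination of the PMB ether.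

Step 12
Reactants: 17 3-[(4-methoxybenzyl)oxy]propanal; 18 2-bromopropene
Product: 19 (3S)-5-[(4-methoxybenzyl)oxy]-2-methylpent-1-en-3-ol
Conditions: CrCl2 (10 mol%), (R)-sulfonamide ligand (Kishi type, 11 mol%), proton sponge (11 mol%), NiCl2·DMP (2 mol%), Mn, Zr(Cp)2Cl2, LiCl, MeCN, rt
Reagents that add atoms: none
Why: Catalytic asymmetric Nozaki–Hiyama–Kishi coupling in which Ni(0) inserts into the C–Br bond, the alkenyl group is transmetallated to the chiral Cr(III) sulfonamide complex and adds to one face of the aldehyde, which sets the (S)-carbinol centre.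

Step 13
Reactants: 19 (3S)-5-[(4-methoxybenzyl)oxy]-2-methylpent-1-en-3-ol
Product: 20 tert-butyl({(3S)-5-[(4-methoxybenzyl)oxy]-2-methylpent-1-en-3-yl}oxy)dimethylsilane
Conditions: TBSCl, imidazole, DMF, rt
Reagents that add atoms: tert-butyldimethylsilyl chloride, CC(C)(C)[Si](C)(C)Cl
Why: Standard silylation (TBSCl/imidazole) of the secondary allylic alcohol.

Step 14
Reactants: 20 tert-butyl({(3S)-5-[(4-methoxybenzyl)oxy]-2-methylpent-1-en-3-yl}oxy)dimethylsilane
Product: 21 (3S)-3-[(tert-butyldimethylsilyl)oxy]-4-methylpent-4-en-1-ol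
Conditions: DDQ, CH2Cl2/pH 7 buffer, 0 °C
Reagents that add atoms: none
Why: Oxidative PMB cleavage with DDQ via the benzylic oxocarbenium ion leaves the allylic silyl ether and the 1,1-disubstituted alkene intact.

Step 15
Reactants: 21 (3S)-3-[(tert-butyldimethylsilyl)oxy]-4-methylpent-4-en-1-ol
Product: 22 tert-butyl{[(3S)-5-iodo-2-methylpent-1-en-3-yl]oxy}dimethylsilane
Conditions: I2, PPh3, imidazole, CH2Cl2, 0 °C to rt
Reagents that add atoms: iodine, II
Why: Appel iodination converts the primary alcohol into the iodide under neutral conditions without touching the allylic silyl ether.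

Step 16
Reactants: 22 tert-butyl{[(3S)-5-iodo-2-methylpent-1-en-3-yl]oxy}dimethylsilane; 14 1-[(1S,3aR,7aS)-3a-methyl-6-[(triisopropylsilyl)oxy]-2,3,3a,4,7,7a-hexahydro-1H-inden-1-yl]ethan-1-one
Product: 25 (2S,5S)-5-[(tert-butyldimethylsilyl)oxy]-6-methyl-2-[(1S,3aR,7aS)-3a-methyl-6-[(triisopropylsilyl)oxy]-2,3,3a,4,7,7a-hexahydro-1H-inden-1-yl]hept-6-en-2-ol, via alkyllithium 23 (not isolated), via organocerium 24 (not isolated)
Conditions: 22 (1.5 equiv), t-BuLi (3.0 equiv), Et2O/pentane, −78 °C; CeCl3, THF, −78 °C; then 14, −78 to −40 °C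
Reagents that add atoms: none
Why: Iodine–lithium exchange and transmetallation give a weakly basic organocerium reagent that adds to the enolisable methyl ketone without epimerising C1, and Felkin–Anh attack anti to the bulky C7a branch (the sense known from Grignard additions to 20-oxo steroids) sets the tertiary carbinol centre as 2S.

Step 17
Reactants: 25 (2S,5S)-5-[(tert-butyldimethylsilyl)oxy]-6-methyl-2-[(1S,3aR,7aS)-3a-methyl-6-[(triisopropylsilyl)oxy]-2,3,3a,4,7,7a-hexahydro-1H-inden-1-yl]hept-6-en-2-ol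
Product: 26 (1S,3aR,7aS)-1-[(2S,5S)-5-[(tert-butyldimethylsilyl)oxy]-6-methyl-2-[(triethylsilyl)oxy]hept-6-en-2-yl]-3a-methyl-6-[(triisopropylsilyl)oxy]-2,3,3a,4,7,7a-hexahydro-1H-indene
Conditions: TESOTf, 2,6-lutidine, CH2Cl2, −78 to 0 °C
Reagents that add atoms: triethylsilyl trifluoromethanesulfonate, CC[Si](CC)(CC)OS(=O)(=O)C(F)(F)F
Why: Silylation of the hindered tertiary alcohol with a silyl triflate removes the only acidic proton, so the enolate generated in the next step cannot be quenched or equilibrated.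

Step 18
Reactants: 26 (1S,3aR,7aS)-1-[(2S,5S)-5-[(tert-butyldimethylsilyl)oxy]-6-methyl-2-[(triethylsilyl)oxy]hept-6-en-2-yl]-3a-methyl-6-[(triisopropylsilyl)oxy]-2,3,3a,4,7,7a-hexahydro-1H-indene
Product: 28 (1S,3aR,7aS)-1-[(2S,5S)-5-[(tert-butyldimethylsilyl)oxy]-6-methyl-2-[(triethylsilyl)oxy]hept-6-en-2-yl]-3a-methyl-2,3,3a,4,7,7a-hexahydro-1H-inden-6-yl trifluoromethanesulfonate, via caesium enolate 27 (not isolated)
Conditions: CsF, PhNTf2, DME, rt
Reagents that add atoms: N-phenylbis(trifluoromethanesulfonimide), O=S(=O)(N(c1ccccc1)S(=O)(=O)C(F)(F)F)C(F)(F)F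
Why: Fluoride cleaves the enol silane and the caesium enolate is O-triflated in situ, so the C5=C6 regiochemistry fixed in the Diels–Alder step is transferred to the enol triflate while the alkyl silyl ethers survive.

Step 19
Reactants: 28 (1S,3aR,7aS)-1-[(2S,5S)-5-[(tert-butyldimethylsilyl)oxy]-6-methyl-2-[(triethylsilyl)oxy]hept-6-en-2-yl]-3a-methyl-2,3,3a,4,7,7a-hexahydro-1H-inden-6-yl trifluoromethanesulfonate; 11 butyl vinyl ether
Product: 31 1-[(1S,3aR,7aS)-1-[(2S,5S)-2,5-dihydroxy-6-methylhept-6-en-2-yl]-3a-methyl-2,3,3a,4,7,7a-hexahydro-1H-inden-6-yl]ethan-1-one, via butoxydiene 29 (not isolated), via enone disilyl ether 30 (not isolated)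
Conditions: Pd(OAc)2 (5 mol%), dppp (10 mol%), Et3N, 11 (5 equiv), DMF, 60 °C; then 5% aq. HF, MeCN, 0 °C to rt
Reagents that add atoms: water, O
Why: The same α-selective Heck coupling with butyl vinyl ether as in step 8 installs the masked acetyl group, and aqueous HF then hydrolyses the 2-butoxydiene to the enone and cleaves both the TES and the TBS ether.

Step 20
Reactants: 31 1-[(1S,3aR,7aS)-1-[(2S,5S)-2,5-dihydroxy-6-methylhept-6-en-2-yl]-3a-methyl-2,3,3a,4,7,7a-hexahydro-1H-inden-6-yl]ethan-1-one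
Product: 32 (3S,6S)-6-[(1S,3aR,7aS)-6-acetyl-3a-methyl-2,3,3a,4,7,7a-hexahydro-1H-inden-1-yl]-6-hydroxy-2-methylhept-1-en-3-yl acetate
Conditions: Ac2O, pyridine, DMAP (cat.), CH2Cl2, 0 °C
Reagents that add atoms: acetic anhydride, CC(=O)OC(C)=O
Why: Acetylation (Ac2O, pyridine, catalytic DMAP) is selective for the secondary allylic alcohol because the tertiary alcohol is too hindered to react at 0 °C.

## Compound list

1 | methyl 3-methylbut-2-enoate | CC(C)=CC(=O)OC | starting material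
2 | methyl (2E)-3-methyl-4-oxobut-2-enoate | O=C/C(C)=C/C(=O)OC | intermediate
3 | but-3-en-2-one | CC(=O)C=C | starting material
4 | 2-[(triisopropylsilyl)oxy]buta-1,3-diene | C=CC(=C)O[Si](C(C)C)(C(C)C)C(C)C | intermediate
5 | methyl (1R,6R)-6-formyl-6-methyl-3-[(triisopropylsilyl)oxy]cyclohex-3-ene-1-carboxylate | O=C[C@]1(C)CC=C(O[Si](C(C)C)(C(C)C)C(C)C)C[C@H]1C(=O)OC | intermediate
6 | methyl (1R,6S)-6-ethenyl-6-methyl-3-[(triisopropylsilyl)oxy]cyclohex-3-ene-1-carboxylate | C=C[C@]1(C)CC=C(O[Si](C(C)C)(C(C)C)C(C)C)C[C@H]1C(=O)OC | intermediate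
7 | (1R,6S)-6-ethenyl-6-methyl-3-[(triisopropylsilyl)oxy]cyclohex-3-ene-1-carbaldehyde | C=C[C@]1(C)CC=C(O[Si](C(C)C)(C(C)C)C(C)C)C[C@H]1C=O | intermediate
8 | (3aR,7aR)-3a-methyl-6-[(triisopropylsilyl)oxy]-2,3,3a,4,7,7a-hexahydro-1H-inden-1-one (trans-fused) | O=C1CC[C@]2(C)CC=C(O[Si](C(C)C)(C(C)C)C(C)C)C[C@@H]12 | intermediate
9 | potassium C1=C2 enolate of ketone 8 | [K+].[O-]C1=CC[C@]2(C)CC=C(O[Si](C(C)C)(C(C)C)C(C)C)C[C@@H]12 | intermediate
10 | (3aS,7aR)-3a-methyl-6-[(triisopropylsilyl)oxy]-3a,4,7,7a-tetrahydro-3H-inden-1-yl trifluoromethanesulfonate | O=S(=O)(OC1=CC[C@]2(C)CC=C(O[Si](C(C)C)(C(C)C)C(C)C)C[C@@H]12)C(F)(F)F | intermediate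
11 | butyl vinyl ether | C=COCCCC | starting material
12 | {[(3aR,7aR)-1-(1-butoxyethenyl)-3a-methyl-3a,4,7,7a-tetrahydro-3H-inden-6-yl]oxy}triisopropylsilane | C=C(OCCCC)C1=CC[C@]2(C)CC=C(O[Si](C(C)C)(C(C)C)C(C)C)C[C@@H]12 | intermediate
13 | 1-[(3aR,7aR)-3a-methyl-6-[(triisopropylsilyl)oxy]-3a,4,7,7a-tetrahydro-3H-inden-1-yl]ethan-1-one | CC(=O)C1=CC[C@]2(C)CC=C(O[Si](C(C)C)(C(C)C)C(C)C)C[C@@H]12 | intermediate
14 | 1-[(1S,3aR,7aS)-3a-methyl-6-[(triisopropylsilyl)oxy]-2,3,3a,4,7,7a-hexahydro-1H-inden-1-yl]ethan-1-one | CC(=O)[C@H]1CC[C@]2(C)CC=C(O[Si](C(C)C)(C(C)C)C(C)C)C[C@@H]12 | intermediate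
15 | propane-1,3-diol | OCCCO | starting material
16 | 3-[(4-methoxybenzyl)oxy]propan-1-ol | COc1ccc(COCCCO)cc1 | intermediate
17 | 3-[(4-methoxybenzyl)oxy]propanal | COc1ccc(COCCC=O)cc1 | intermediate
18 | 2-bromopropene | C=C(C)Br | starting material
19 | (3S)-5-[(4-methoxybenzyl)oxy]-2-methylpent-1-en-3-ol | C=C(C)[C@H](CCOCc1ccc(OC)cc1)O | intermediate
20 | tert-butyl({(3S)-5-[(4-methoxybenzyl)oxy]-2-methylpent-1-en-3-yl}oxy)dimethylsilane | C=C(C)[C@H](CCOCc1ccc(OC)cc1)O[Si](C)(C)C(C)(C)C | intermediate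
21 | (3S)-3-[(tert-butyldimethylsilyl)oxy]-4-methylpent-4-en-1-ol | C=C(C)[C@H](CCO)O[Si](C)(C)C(C)(C)C | intermediate
22 | tert-butyl{[(3S)-5-iodo-2-methylpent-1-en-3-yl]oxy}dimethylsilane | C=C(C)[C@H](CCI)O[Si](C)(C)C(C)(C)C | intermediate
23 | {(3S)-3-[(tert-butyldimethylsilyl)oxy]-4-methylpent-4-en-1-yl}lithium | C=C(C)[C@H](CC[Li])O[Si](C)(C)C(C)(C)C | intermediate
24 | dichloro{(3S)-3-[(tert-butyldimethylsilyl)oxy]-4-methylpent-4-en-1-yl}cerium | C=C(C)[C@H](CC[Ce](Cl)Cl)O[Si](C)(C)C(C)(C)C | intermediate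
25 | (2S,5S)-5-[(tert-butyldimethylsilyl)oxy]-6-methyl-2-[(1S,3aR,7aS)-3a-methyl-6-[(triisopropylsilyl)oxy]-2,3,3a,4,7,7a-hexahydro-1H-inden-1-yl]hept-6-en-2-ol | C=C(C)[C@H](CC[C@](C)(O)[C@H]1CC[C@]2(C)CC=C(O[Si](C(C)C)(C(C)C)C(C)C)C[C@@H]12)O[Si](C)(C)C(C)(C)C | intermediate
26 | (1S,3aR,7aS)-1-[(2S,5S)-5-[(tert-butyldimethylsilyl)oxy]-6-methyl-2-[(triethylsilyl)oxy]hept-6-en-2-yl]-3a-methyl-6-[(triisopropylsilyl)oxy]-2,3,3a,4,7,7a-hexahydro-1H-indene | C=C(C)[C@H](CC[C@](C)(O[Si](CC)(CC)CC)[C@H]1CC[C@]2(C)CC=C(O[Si](C(C)C)(C(C)C)C(C)C)C[C@@H]12)O[Si](C)(C)C(C)(C)C | intermediate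
27 | caesium C5=C6 enolate formed from 26 by loss of the TIPS group | [Cs+].C=C(C)[C@H](CC[C@](C)(O[Si](CC)(CC)CC)[C@H]1CC[C@]2(C)CC=C([O-])C[C@@H]12)O[Si](C)(C)C(C)(C)C | intermediate
28 | (1S,3aR,7aS)-1-[(2S,5S)-5-[(tert-butyldimethylsilyl)oxy]-6-methyl-2-[(triethylsilyl)oxy]hept-6-en-2-yl]-3a-methyl-2,3,3a,4,7,7a-hexahydro-1H-inden-6-yl trifluoromethanesulfonate | C=C(C)[C@H](CC[C@](C)(O[Si](CC)(CC)CC)[C@H]1CC[C@]2(C)CC=C(OS(=O)(=O)C(F)(F)F)C[C@@H]12)O[Si](C)(C)C(C)(C)C | intermediate
29 | (1S,3aR,7aS)-6-(1-butoxyethenyl)-1-[(2S,5S)-5-[(tert-butyldimethylsilyl)oxy]-6-methyl-2-[(triethylsilyl)oxy]hept-6-en-2-yl]-3a-methyl-2,3,3a,4,7,7a-hexahydro-1H-indene | C=C(C)[C@H](CC[C@](C)(O[Si](CC)(CC)CC)[C@H]1CC[C@]2(C)CC=C(C(=C)OCCCC)C[C@@H]12)O[Si](C)(C)C(C)(C)C | intermediate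
30 | 1-[(1S,3aR,7aS)-1-[(2S,5S)-5-[(tert-butyldimethylsilyl)oxy]-6-methyl-2-[(triethylsilyl)oxy]hept-6-en-2-yl]-3a-methyl-2,3,3a,4,7,7a-hexahydro-1H-inden-6-yl]ethan-1-one | C=C(C)[C@H](CC[C@](C)(O[Si](CC)(CC)CC)[C@H]1CC[C@]2(C)CC=C(C(C)=O)C[C@@H]12)O[Si](C)(C)C(C)(C)C | intermediate
31 | 1-[(1S,3aR,7aS)-1-[(2S,5S)-2,5-dihydroxy-6-methylhept-6-en-2-yl]-3a-methyl-2,3,3a,4,7,7a-hexahydro-1H-inden-6-yl]ethan-1-one | C=C(C)[C@H](CC[C@](C)(O)[C@H]1CC[C@]2(C)CC=C(C(C)=O)C[C@@H]12)O | intermediate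
32 | (3S,6S)-6-[(1S,3aR,7aS)-6-acetyl-3a-methyl-2,3,3a,4,7,7a-hexahydro-1H-inden-1-yl]-6-hydroxy-2-methylhept-1-en-3-yl acetate | C=C(C)[C@H](CC[C@](C)(O)[C@H]1CC[C@]2(C)CC=C(C(C)=O)C[C@@H]12)OC(C)=O | target

## Step count and risks

Total step count: 20.
Longest linear sequence: 13 steps (steps 1, 3 to 9 and 16 to 20).

Step 6 (the proposed new step) is the most uncertain: the acyl rhodium hydride may decarbonylate instead of cyclising, or the strained trans-fused ring may close too slowly. The fallback uses only known chemistry, sets out from 5 and comes back to the route at 8. Horner–Wadsworth–Emmons olefination of 5 with trimethyl phosphonoacetate and NaH gives methyl (1R,6S)-6-[(1E)-3-methoxy-3-oxoprop-1-en-1-yl]-6-methyl-3-[(triisopropylsilyl)oxy]cyclohex-3-ene-1-carboxylate F1. Conjugate reduction with Mg in MeOH gives methyl (1R,6R)-6-(3-methoxy-3-oxopropyl)-6-methyl-3-[(triisopropylsilyl)oxy]cyclohex-3-ene-1-carboxylate F2. Dieckmann condensation (KOtBu, THF) closes the five-membered ring as methyl (3aS,7aR)-3a-methyl-1-oxo-6-[(triisopropylsilyl)oxy]-2,3,3a,4,7,7a-hexahydro-1H-indene-2-carboxylate F3 (C2 epimers and enol), and Krapcho demethoxycarbonylation (LiCl, wet DMSO, 130 °C) gives 8. This sequence is second choice because its basic steps can epimerise C7a.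

Step 16 is the next risk: the facial bias at the methyl ketone rests on the Felkin–Anh model and the 20-oxo steroid analogy, and it could be the reverse of the prediction. The fallback exchanges the order in which methyl and chain are attached, which inverts the configuration at the carbinol carbon for the same facial preference; it is therefore used if the major product of step 16 is the 2R epimer. It sets out from enol triflate 10, uses alkyllithium 23, and comes back at 25. Pd-catalysed aminocarbonylation of 10 (CO, MeNHOMe·HCl, Et3N, Pd(OAc)2/dppp) gives (3aR,7aR)-N-methoxy-N,3a-dimethyl-6-[(triisopropylsilyl)oxy]-3a,4,7,7a-tetrahydro-3H-indene-1-carboxamide F4. Hydrogenation as in step 9 gives (1S,3aR,7aS)-N-methoxy-N,3a-dimethyl-6-[(triisopropylsilyl)oxy]-2,3,3a,4,7,7a-hexahydro-1H-indene-1-carboxamide F5. Addition of 23 gives (4S)-4-[(tert-butyldimethylsilyl)oxy]-5-methyl-1-[(1S,3aR,7aS)-3a-methyl-6-[(triisopropylsilyl)oxy]-2,3,3a,4,7,7a-hexahydro-1H-inden-1-yl]hex-5-en-1-one F6, and MeMgBr with CeCl3 at −78 °C then gives 25.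

Step 3 is the third risk: this trisubstituted formyl acrylate may react slowly or with low enantioselectivity under the chiral catalyst. The fallback replaces catalytic enantiocontrol by resolution, sets out from 2 and 4 and comes back at 5. Me2AlCl-promoted Diels–Alder reaction in CH2Cl2 at −78 °C gives the racemic trans adduct methyl rac-(1R,6R)-6-formyl-6-methyl-3-[(triisopropylsilyl)oxy]cyclohex-3-ene-1-carboxylate F7; the regiochemistry and the trans relationship are unchanged. The enantiomers are separated by preparative chiral SFC to give 5.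

## Further compounds

F1 | step 6 | methyl (1R,6S)-6-[(1E)-3-methoxy-3-oxoprop-1-en-1-yl]-6-methyl-3-[(triisopropylsilyl)oxy]cyclohex-3-ene-1-carboxylate | COC(=O)/C=C/[C@]1(C)CC=C(O[Si](C(C)C)(C(C)C)C(C)C)C[C@H]1C(=O)OC
F2 | step 6 | methyl (1R,6R)-6-(3-methoxy-3-oxopropyl)-6-methyl-3-[(triisopropylsilyl)oxy]cyclohex-3-ene-1-carboxylate | COC(=O)CC[C@]1(C)CC=C(O[Si](C(C)C)(C(C)C)C(C)C)C[C@H]1C(=O)OC
F3 | step 6 | methyl (3aS,7aR)-3a-methyl-1-oxo-6-[(triisopropylsilyl)oxy]-2,3,3a,4,7,7a-hexahydro-1H-indene-2-carboxylate (C2 unassigned) | O=C1C(C(=O)OC)C[C@]2(C)CC=C(O[Si](C(C)C)(C(C)C)C(C)C)C[C@@H]12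
F4 | step 16 | (3aR,7aR)-N-methoxy-N,3a-dimethyl-6-[(triisopropylsilyl)oxy]-3a,4,7,7a-tetrahydro-3H-indene-1-carboxamide | CON(C)C(=O)C1=CC[C@]2(C)CC=C(O[Si](C(C)C)(C(C)C)C(C)C)C[C@@H]12
F5 | step 16 | (1S,3aR,7aS)-N-methoxy-N,3a-dimethyl-6-[(triisopropylsilyl)oxy]-2,3,3a,4,7,7a-hexahydro-1H-indene-1-carboxamide | CON(C)C(=O)[C@H]1CC[C@]2(C)CC=C(O[Si](C(C)C)(C(C)C)C(C)C)C[C@@H]12
F6 | step 16 | (4S)-4-[(tert-butyldimethylsilyl)oxy]-5-methyl-1-[(1S,3aR,7aS)-3a-methyl-6-[(triisopropylsilyl)oxy]-2,3,3a,4,7,7a-hexahydro-1H-inden-1-yl]hex-5-en-1-one | C=C(C)[C@H](CCC(=O)[C@H]1CC[C@]2(C)CC=C(O[Si](C(C)C)(C(C)C)C(C)C)C[C@@H]12)O[Si](C)(C)C(C)(C)C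
F7 | step 3 | methyl rac-(1R,6R)-6-formyl-6-methyl-3-[(triisopropylsilyl)oxy]cyclohex-3-ene-1-carboxylate (racemate, written as the pair of enantiomers) | O=C[C@]1(C)CC=C(O[Si](C(C)C)(C(C)C)C(C)C)C[C@H]1C(=O)OC.O=C[C@@]1(C)CC=C(O[Si](C(C)C)(C(C)C)C(C)C)C[C@@H]1C(=O)OC
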